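Monday's flask held 63.5% of its partner charge as target at the last reading, and Thursday's, with less substrate, held 36.2%. That gap is what I followed.

| flask | substrate | partner | time |
|---|---|---|---|
| Thursday's | 200 mM | 200 mM |  |
| Monday's | 400 mM | 200 mM |  |
| Friday's | 200 mM | 100 mM |  |
| Tuesday's | 66.0 mM | 600 mM | 170 min |

| Thursday's run: time / min | Thursday's run: [target] / mM | Monday's run: time / min | Monday's run: [target] / mM | Friday's run: time / min | Friday's run: [target] / mM |
|---|---|---|---|---|---|
| 21 | 26.7 | 21 | 64.3 | 21 | 11.9 |
| 42 | 47.6 | 42 | 103.3 | 42 | 23.6 |
| 64 | 61.0 | 64 | 119.1 | 64 | 33.1 |
| 85 | 65.0 | 85 | 125.6 | 85 | 39.2 |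
| 110 | 69.9 | 110 | 129.4 | 110 | 43.0 |
| 130 | 72.5 | 130 | 127.7 | 130 | 46.2 |
| 150 | 73.9 | 150 | 125.9 | 150 | 45.0 |
| 170 | 72.4 | 170 | 127.0 | 170 | 48.7 |

(standard deviation of a reading: 1 mM)

* the power of [partner] that the first rate follows, about the charge of the Thursday's run; measure it at two percent of substrate made into target
* the power of [substrate] that the first rate follows, about the charge of the Thursday's run; measure it at two percent of substrate made into target (one fixed amount of target, the same in the runs compared)
* target in the Tuesday's run at 170 min, as a share of the substrate charged

- Overall: substrate + partner -> target.
- Constant volume, constant temperature.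
- An order is taken over about fifteen percent of the charge, up and down.

I began with the rate. Over the first span, Monday's substrate at twice Thursday's gave a power of 1.27. Thursday's partner at twice Friday's gave 1.17. I read both as orders near one, with the scatter of single readings.

Thursday's first span turned 0.00636 /min of the substrate charge. Tuesday's partner stood at 9.09 times its substrate. As a rough estimate I scaled Thursday's pace by the partner charges, to 0.0191 /min. The half-time of that estimated pace, 36.3 min, is shorter than 170 min, so I counted Tuesday's charge as turned.

Then I looked at the slowing. I defined the leak ratio: partner charge not standing as target at the last reading, per unit of target. It read 1.76 on Thursday, 0.575 on Monday and 1.05 on Friday. In logarithms it follows substrate with power 1.62 downward and partner with power 0.743 upward. Tuesday's charge adds 1.13 powers of ten, so I put its leak ratio at 23.9. I supposed that a lost target costs two partners, the one that made it and the one that removed it. The kept share of turned substrate is then two over two plus the ratio, 7.72%, and that was my number.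

The forecast said 62%, with powers 1.3 in substrate and 1.2 in partner, holding that “equilibrium alone doesn't explain it”.

The flask gave 5.77%, with powers 1.1 and 1.0. Its steps were these:

    substrate + partner → target (0.03522 /M/min)
    target + partner → side product (0.07800 /M/min)
    substrate + partner + target → 2 target (0.8400 /M²/min)
    partner → lost reagent (0.003414 /min)

My kept share of 7.72% stood 1.34 times the result. A fit with the main steps alone gave 6.56% for Tuesday's flask. Put back through the same rule, with the charge counted as turned, the result means a leak ratio of 32.7, above my 23.9. Thursday's reading of 1.76 lies 1.13 powers of ten below my 23.9, and Monday's reading of 0.575 lies 1.62 powers of ten below it.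

The earlier runs and the new flask were generated by integration for an exercise; scatter was added.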